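**Retrosynthetic overview**
1. The target 28 comes from triol 25 by acetylation of the C13 hydroxyl and esterification of the C8 hydroxyl with epoxy acid 27.
2. 25 comes from bicyclic lactol 21 by a ring expansion: the butenolide γ-carbon C6 is inserted into the C5–O bond of the six-membered acetal ring. This forms C5–C6, the nine-membered oxonane (ten-membered carbocycle) and the C5=C6 bond.
3. 21 comes from the aldol union (C8–C9) of tetrahydrofuran methyl ketone 14 with butenolide aldehyde 6, followed by chelation-controlled methyl addition at C10.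
4. 14 comes from (S)-2-methylglycidol (C4) by allyl opening, cross-metathesis and cis-selective oxidative cyclisation; 6 comes from but-2-yne-1,4-diol by carbomagnesiation and carboxylation.
5. Ring order: butenolide, then tetrahydrofuran, then the transient six-membered acetal, then the oxonane by ring expansion.

Assumption: 7 and 27 are bought as single enantiomers; atoms are labelled C1–C15 as in germacranolides (C12 = lactone C=O on C11, lactone O on C6, C13 = CH2O on C11, C14 = methyl on C10, C15 = methyl on C4).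

**Fragment 1 (butenolide aldehyde)**

Step 1
Reactants: 1 but-2-yne-1,4-diol; 2 vinylmagnesium chloride
Product: 4 4-ethenyl-3-(hydroxymethyl)furan-2(5H)-one, via alkenylmagnesium chelate 3 (not isolated)
Conditions: 2 (4 equiv), CuI (10 mol %), THF–toluene, 65 °C; CO2 (1 atm), 0 °C; 2 M HCl
Reagents that add atoms: carbon dioxide (O=C=O)
Why: Anti-carbomagnesiation of the bis(alkoxide) (Duboudin/Fallis carbometalation of propargylic alcohols) puts the vinyl group on C7 and a chelated alkenyl–Mg on C11, so carboxylation and acid work-up lactonise onto the cis CH2O arm and give the fully substituted butenolide in one operation.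

Step 2
Reactants: 4 4-ethenyl-3-(hydroxymethyl)furan-2(5H)-one
Product: 5 3-{[(tert-butyldimethylsilyl)oxy]methyl}-4-ethenylfuran-2(5H)-one
Conditions: TBSCl, imidazole, DMF, 0 °C → rt
Reagents that add atoms: tert-butyldimethylsilyl chloride (CC(C)(C)[Si](C)(C)Cl)
Why: Silyl protection of the primary alcohol; a silyl ether is carried instead of the final acetate because a C13 acetate would be expelled from the furanolate generated in step 14.

Step 3
Reactants: 5 3-{[(tert-butyldimethylsilyl)oxy]methyl}-4-ethenylfuran-2(5H)-one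
Product: 6 4-{[(tert-butyldimethylsilyl)oxy]methyl}-5-oxo-2,5-dihydrofuran-3-carbaldehyde
Conditions: O3, CH2Cl2, −78 °C (indicator end-point); Me2S
Reagents that add atoms: ozone ([O-][O+]=O)
Why: Ozonolysis with reductive work-up cleaves only the monosubstituted vinyl group (the tetrasubstituted, electron-poor ring alkene is inert) and unveils the C8 aldehyde.

**Fragment 2 (tetrahydrofuran ketone)**

Step 4
Reactants: 7 (S)-(2-methyloxiran-2-yl)methanol; 8 allylmagnesium chloride
Product: 9 (2R)-2-methylhex-5-ene-1,2-diol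
Conditions: 8 (2.5 equiv), CuI (10 mol %), THF, −40 → 0 °C; aq. NH4Cl
Reagents that add atoms: none
Why: Copper-catalysed Grignard opening of the epoxide at its CH2 terminus (SN2) does not touch the quaternary carbinol, so the glycidol stereocentre becomes C4 (R).

Step 5
Reactants: 9 (2R)-2-methylhex-5-ene-1,2-diol; 10 (E)-but-2-ene
Product: 11 (2R,5E)-2-methylhept-5-ene-1,2-diol
Conditions: 10 (excess), second-generation Hoveyda–Grubbs catalyst (2 mol %), CH2Cl2, 40 °C, sealed tube
Reagents that add atoms: none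
Why: Olefin cross-metathesis caps the terminal alkene with the methyl group that becomes C9; any minor Z isomer only gives the C10 epimer of 12, which converges at ketone 14.

Step 6
Reactants: 11 (2R,5E)-2-methylhept-5-ene-1,2-diol
Product: 12 (1S)-1-[(2S,5R)-5-(hydroxymethyl)-5-methyloxolan-2-yl]ethan-1-ol
Conditions: OsO4 (5 mol %), Me3NO·2H2O (2 equiv), camphorsulfonic acid, CH2Cl2, rt
Reagents that add atoms: trimethylamine N-oxide (C[N+](C)(C)[O-])
Why: Osmium-catalysed oxidative cyclisation of a 1,2-diol onto an alkene (Donohoe) adds O–C1 and HO–C10 syn through a chelated osmate ester, which gives only the 2,5-cis tetrahydrofuran, so C1 (S) is set by C4.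

Step 7
Reactants: 12 (1S)-1-[(2S,5R)-5-(hydroxymethyl)-5-methyloxolan-2-yl]ethan-1-ol
Product: 13 (1S)-1-[(2S,5R)-5-methyl-5-{[(triethylsilyl)oxy]methyl}oxolan-2-yl]ethan-1-ol
Conditions: TESCl (1.05 equiv), imidazole, CH2Cl2, −40 °C
Reagents that add atoms: triethylsilyl chloride (CC[Si](Cl)(CC)CC)
Why: Kinetically selective silylation of the primary hydroxyl over the secondary one.

Step 8
Reactants: 13 (1S)-1-[(2S,5R)-5-methyl-5-{[(triethylsilyl)oxy]methyl}oxolan-2-yl]ethan-1-ol
Product: 14 1-[(2S,5R)-5-methyl-5-{[(triethylsilyl)oxy]methyl}oxolan-2-yl]ethan-1-one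
Conditions: n-Pr4N[RuO4] (5 mol %), N-methylmorpholine N-oxide, 4 Å MS, CH2Cl2, rt
Reagents that add atoms: none
Why: Ley–Griffith oxidation gives the methyl ketone under neutral conditions that neither epimerise C1 nor cleave the TES ether.

**Union and endgame**

Step 9
Reactants: 14 1-[(2S,5R)-5-methyl-5-{[(triethylsilyl)oxy]methyl}oxolan-2-yl]ethan-1-one
Product: 15 triethyl({(2R,5S)-2-methyl-5-[1-(trimethylsilyloxy)ethenyl]oxolan-2-yl}methoxy)silane
Conditions: LDA, THF, −78 °C; TMSCl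
Reagents that add atoms: trimethylsilyl chloride (C[Si](C)(C)Cl)
Why: Kinetic deprotonation at the methyl group and O-silylation give the terminal silyl enol ether without disturbing the α-alkoxy stereocentre C1.

Step 10
Reactants: 15 triethyl({(2R,5S)-2-methyl-5-[1-(trimethylsilyloxy)ethenyl]oxolan-2-yl}methoxy)silane; 6 4-{[(tert-butyldimethylsilyl)oxy]methyl}-5-oxo-2,5-dihydrofuran-3-carbaldehyde
Product: 17 3-{[(tert-butyldimethylsilyl)oxy]methyl}-4-{(1S)-1-hydroxy-3-[(2S,5R)-5-methyl-5-{[(triethylsilyl)oxy]methyl}oxolan-2-yl]-3-oxopropyl}furan-2(5H)-one, via trichlorosilyl aldolate 16 (not isolated)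
Conditions: SiCl4 (1.2 equiv), binaphthyl bisphosphoramide catalyst (5 mol %, the enantiomer that directs attack to the Si face of 6), i-Pr2NEt (0.1 equiv), CH2Cl2, −78 °C; aq. KF/NaHCO3
Reagents that add atoms: none
Why: Lewis-base-activated SiCl4 Mukaiyama aldol addition (Denmark) proceeds through an open transition state, so the chiral catalyst sets C8 (S) by Si-face attack on the conjugated aldehyde.

Step 11
Reactants: 17 3-{[(tert-butyldimethylsilyl)oxy]methyl}-4-{(1S)-1-hydroxy-3-[(2S,5R)-5-methyl-5-{[(triethylsilyl)oxy]methyl}oxolan-2-yl]-3-oxopropyl}furan-2(5H)-one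
Product: 18 3-{[(tert-butyldimethylsilyl)oxy]methyl}-4-{(1S)-3-[(2S,5R)-5-methyl-5-{[(triethylsilyl)oxy]methyl}oxolan-2-yl]-3-oxo-1-[(triethylsilyl)oxy]propyl}furan-2(5H)-one
Conditions: TESOTf, 2,6-lutidine, CH2Cl2, −78 °C
Reagents that add atoms: triethylsilyl triflate (CC[Si](CC)(CC)OS(=O)(=O)C(F)(F)F)
Why: Silylation of the secondary carbinol removes β-chelation and the dehydration/retro-aldol pathways before the carbonyl addition.

Step 12
Reactants: 18 3-{[(tert-butyldimethylsilyl)oxy]methyl}-4-{(1S)-3-[(2S,5R)-5-methyl-5-{[(triethylsilyl)oxy]methyl}oxolan-2-yl]-3-oxo-1-[(triethylsilyl)oxy]propyl}furan-2(5H)-one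
Product: 19 3-{[(tert-butyldimethylsilyl)oxy]methyl}-4-{(1S,3R)-3-hydroxy-3-[(2S,5R)-5-methyl-5-{[(triethylsilyl)oxy]methyl}oxolan-2-yl]-1-[(triethylsilyl)oxy]butyl}furan-2(5H)-one
Conditions: MeTiCl3 (2 equiv, from TiCl4 and MeLi), CH2Cl2–Et2O, −78 °C; aq. NH4Cl
Reagents that add atoms: methyltitanium trichloride (C[Ti](Cl)(Cl)Cl)
Why: Cram-chelate carbonyl addition: the titanium reagent binds the ketone oxygen and the ring oxygen on C1 and delivers methyl from the face of the C1–H, giving C10 (R); the non-basic reagent spares the lactone, its acidic C6–H2 and the silyl ethers.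

Step 13
Reactants: 19 3-{[(tert-butyldimethylsilyl)oxy]methyl}-4-{(1S,3R)-3-hydroxy-3-[(2S,5R)-5-methyl-5-{[(triethylsilyl)oxy]methyl}oxolan-2-yl]-1-[(triethylsilyl)oxy]butyl}furan-2(5H)-one
Product: 21 bicyclic lactol (C5 hemiacetal closed onto the C10 oxygen; 3,8-dioxabicyclo[3.2.1]octan-2-ol core; 4R,1S,10R,8S; C5 anomers), via hydroxy aldehyde 20 (not isolated)
Conditions: (COCl)2, DMSO, CH2Cl2, −78 → −35 °C; Et3N, −78 °C → rt
Reagents that add atoms: none
Why: Swern conditions oxidise a primary triethylsilyl ether directly to the aldehyde while secondary TES and TBS ethers survive, and the cis-placed tertiary C10 hydroxyl then closes the six-membered lactol spontaneously.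

Step 14
Reactants: 21 bicyclic lactol
Product: 25 (1S,4R,5E,8S,10R)-1,4-epoxy-8,10,13-trihydroxygermacra-5,7(11)-dien-12,6-olide, via silyloxyfuran acetal 22 (not isolated), via bridged adduct 23 (not isolated), via silylated macrocycle 24 (not isolated)
Conditions: TMSOTf (3.3 equiv), Et3N (3.6 equiv), CH2Cl2 (5 mM), 0 °C; TMSOTf (1 equiv), −78 → −30 °C; DBU (5 equiv), −30 °C → rt; HF·pyridine, THF, 0 °C
Reagents that add atoms: none
Why: Proposed new method: ring expansion of a lactol by side-chain insertion — silylation turns the butenolide into a 2-silyloxyfuran and the lactol into a silyl acetal, TMSOTf ionises the acetal to the bridged oxocarbenium ion, and the tethered furan carbon C6 attacks C5 in a seven-membered ring closure (much easier than a direct ten-membered one); DBU then removes the C6–H of the regenerated butenolide and the furanolate expels the C5–O bond (E1cB), so the six-membered acetal ring becomes the nine-membered oxonane/ten-membered carbocycle, the ring itself forces the required C5=C6 geometry, and the C10 hydroxyl is released; no step is pericyclic, and the closest known chemistry is ring expansion by side-chain insertion with C–heteroatom cleavage (Zip-type transacylations), vinylogous Mukaiyama addition of silyloxyfurans to cyclic oxocarbenium ions, and base-induced β-elimination of γ-(α-oxyalkyl)butenolides to γ-ylidenebutenolides.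

Step 15
Reactants: 25 (1S,4R,5E,8S,10R)-1,4-epoxy-8,10,13-trihydroxygermacra-5,7(11)-dien-12,6-olide
Product: 26 (1S,4R,5E,8S,10R)-13-acetoxy-1,4-epoxy-8,10-dihydroxygermacra-5,7(11)-dien-12,6-olide
Conditions: Ac2O (1.1 equiv), 2,4,6-collidine, CH2Cl2, −20 °C
Reagents that add atoms: acetic anhydride (CC(=O)OC(C)=O)
Why: Chemoselective acylation: the primary C13 hydroxyl reacts far faster with one equivalent of anhydride than the ring-bound secondary C8 hydroxyl and the tertiary C10 hydroxyl.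

Step 16
Reactants: 26 (1S,4R,5E,8S,10R)-13-acetoxy-1,4-epoxy-8,10-dihydroxygermacra-5,7(11)-dien-12,6-olide; 27 (2S)-2-methyloxirane-2-carboxylic acid
Product: 28 (1S,4R,5E,8S,10R)-13-acetoxy-1,4-epoxy-10-hydroxy-8-{[(2S)-2-methyloxirane-2-carbonyl]oxy}germacra-5,7(11)-dien-12,6-olide
Conditions: 27 (1.5 equiv), EDC·HCl, DMAP (0.2 equiv), CH2Cl2, 0 °C → rt
Reagents that add atoms: none
Why: Steglich esterification of the remaining secondary alcohol with the enantiopure epoxy acid; the tertiary C10 hydroxyl does not react and the epoxide stereocentre is not involved.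

**Compound list**
1 | but-2-yne-1,4-diol | OCC#CCO | starting material
2 | vinylmagnesium chloride | C=C[Mg]Cl | starting material
3 | (Z)-alkenylmagnesium chelate: 2-ethenyl-3-(chloromagnesio)but-2-ene-1,4-diol bis(chloromagnesium alkoxide), vinyl anti to Mg | C=C/C(CO[Mg]Cl)=C(/[Mg]Cl)CO[Mg]Cl | intermediate
4 | 4-ethenyl-3-(hydroxymethyl)furan-2(5H)-one | C=CC1=C(CO)C(=O)OC1 | intermediate
5 | 3-{[(tert-butyldimethylsilyl)oxy]methyl}-4-ethenylfuran-2(5H)-one | C=CC1=C(CO[Si](C)(C)C(C)(C)C)C(=O)OC1 | intermediate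
6 | 4-{[(tert-butyldimethylsilyl)oxy]methyl}-5-oxo-2,5-dihydrofuran-3-carbaldehyde | O=CC1=C(CO[Si](C)(C)C(C)(C)C)C(=O)OC1 | intermediate
7 | (S)-(2-methyloxiran-2-yl)methanol | OC[C@@]1(C)CO1 | starting material
8 | allylmagnesium chloride | C=CC[Mg]Cl | starting material
9 | (2R)-2-methylhex-5-ene-1,2-diol | OC[C@@](O)(C)CCC=C | intermediate
10 | (E)-but-2-ene | C/C=C/C | starting material
11 | (2R,5E)-2-methylhept-5-ene-1,2-diol | OC[C@@](O)(C)CC/C=C/C | intermediate
12 | (1S)-1-[(2S,5R)-5-(hydroxymethyl)-5-methyloxolan-2-yl]ethan-1-ol | OC[C@@]1(C)CC[C@H](O1)[C@H](C)O | intermediate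
13 | (1S)-1-[(2S,5R)-5-methyl-5-{[(triethylsilyl)oxy]methyl}oxolan-2-yl]ethan-1-ol | CC[Si](CC)(CC)OC[C@@]1(C)CC[C@H](O1)[C@H](C)O | intermediate
14 | 1-[(2S,5R)-5-methyl-5-{[(triethylsilyl)oxy]methyl}oxolan-2-yl]ethan-1-one | CC[Si](CC)(CC)OC[C@@]1(C)CC[C@H](O1)C(C)=O | intermediate
15 | triethyl({(2R,5S)-2-methyl-5-[1-(trimethylsilyloxy)ethenyl]oxolan-2-yl}methoxy)silane | CC[Si](CC)(CC)OC[C@@]1(C)CC[C@H](O1)C(=C)O[Si](C)(C)C | intermediate
16 | trichlorosilyl ether of aldol 17 (8S) | CC[Si](CC)(CC)OC[C@@]1(C)CC[C@H](O1)C(=O)C[C@H](O[Si](Cl)(Cl)Cl)C2=C(CO[Si](C)(C)C(C)(C)C)C(=O)OC2 | intermediate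
17 | 3-{[(tert-butyldimethylsilyl)oxy]methyl}-4-{(1S)-1-hydroxy-3-[(2S,5R)-5-methyl-5-{[(triethylsilyl)oxy]methyl}oxolan-2-yl]-3-oxopropyl}furan-2(5H)-one | CC[Si](CC)(CC)OC[C@@]1(C)CC[C@H](O1)C(=O)C[C@H](O)C2=C(CO[Si](C)(C)C(C)(C)C)C(=O)OC2 | intermediate
18 | C8 triethylsilyl ether of 17 | CC[Si](CC)(CC)OC[C@@]1(C)CC[C@H](O1)C(=O)C[C@H](O[Si](CC)(CC)CC)C2=C(CO[Si](C)(C)C(C)(C)C)C(=O)OC2 | intermediate
19 | 3-{[(tert-butyldimethylsilyl)oxy]methyl}-4-{(1S,3R)-3-hydroxy-3-[(2S,5R)-5-methyl-5-{[(triethylsilyl)oxy]methyl}oxolan-2-yl]-1-[(triethylsilyl)oxy]butyl}furan-2(5H)-one | CC[Si](CC)(CC)OC[C@@]1(C)CC[C@H](O1)[C@](C)(O)C[C@H](O[Si](CC)(CC)CC)C2=C(CO[Si](C)(C)C(C)(C)C)C(=O)OC2 | intermediate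
20 | (2R,5S)-5-{(2R,4S)-4-[4-({[tert-butyl(dimethyl)silyl]oxy}methyl)-5-oxo-2,5-dihydrofuran-3-yl]-2-hydroxy-4-[(triethylsilyl)oxy]butan-2-yl}-2-methyloxolane-2-carbaldehyde | O=C[C@@]1(C)CC[C@H](O1)[C@](C)(O)C[C@H](O[Si](CC)(CC)CC)C2=C(CO[Si](C)(C)C(C)(C)C)C(=O)OC2 | intermediate
21 | bicyclic lactol of 20 (C5–OH carbon bonded to the C10 oxygen; 4R,1S,10R,8S; both C5 anomers) | OC1[C@@]2(C)CC[C@H](O2)[C@](C)(O1)C[C@H](O[Si](CC)(CC)CC)C3=C(CO[Si](C)(C)C(C)(C)C)C(=O)OC3 | intermediate
22 | O-trimethylsilyl acetal of 21 with the butenolide as its 2-(trimethylsilyloxy)furan | C[Si](C)(C)OC1[C@@]2(C)CC[C@H](O2)[C@](C)(O1)C[C@H](O[Si](CC)(CC)CC)c3coc(O[Si](C)(C)C)c3CO[Si](C)(C)C(C)(C)C | intermediate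
23 | bridged adduct: C5–C6 bonded butenolide in which C5 still carries the O–C10 bridge (oxepane ring C5–C6–C7–C8–C9–C10–O; C5/C6 epimers) | O=C1OC2C(=C1CO[Si](C)(C)C(C)(C)C)[C@@H](O[Si](CC)(CC)CC)C[C@@]5(C)OC2[C@@]3(C)CC[C@@H]5O3 | intermediate
24 | (1S,4R,5E,8S,10R)-13-(tert-butyldimethylsilyloxy)-1,4-epoxy-10-hydroxy-8-(triethylsilyloxy)germacra-5,7(11)-dien-12,6-olide | CC(C)(C)[Si](C)(C)OCC1=C2/C(=C\[C@@]3(C)CC[C@H](O3)[C@](C)(O)C[C@@H]2O[Si](CC)(CC)CC)OC1=O | intermediate
25 | (1S,4R,5E,8S,10R)-1,4-epoxy-8,10,13-trihydroxygermacra-5,7(11)-dien-12,6-olide | OCC1=C2/C(=C\[C@@]3(C)CC[C@H](O3)[C@](C)(O)C[C@@H]2O)OC1=O | intermediate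
26 | (1S,4R,5E,8S,10R)-13-acetoxy-1,4-epoxy-8,10-dihydroxygermacra-5,7(11)-dien-12,6-olide | CC(=O)OCC1=C2/C(=C\[C@@]3(C)CC[C@H](O3)[C@](C)(O)C[C@@H]2O)OC1=O | intermediate
27 | (2S)-2-methyloxirane-2-carboxylic acid | OC(=O)[C@]1(C)CO1 | starting material
28 | (1S,4R,5E,8S,10R)-13-acetoxy-1,4-epoxy-10-hydroxy-8-{[(2S)-2-methyloxirane-2-carbonyl]oxy}germacra-5,7(11)-dien-12,6-olide (CNP0142137.1) | CC(=O)OCC1=C2/C(=C\[C@@]3(C)CC[C@H](O3)[C@](C)(O)C[C@@H]2OC(=O)[C@]2(C)CO2)OC1=O | target

**Step count**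
Total steps: 16. Longest linear sequence: 13 (steps 4–16, from 7). Fragment 1 (steps 1–3) joins at step 10.

**Three steps most likely to fail**

Step 14 (the new ring expansion). The oxocarbenium ion may not be captured by C6, or the freed C10 alkoxide may re-add; DBU could also epimerise C8. The fallback uses only known reactions, sets out from 19 and comes back at 25. 19 is silylated at the tertiary hydroxyl (TMSOTf, 2,6-lutidine) to the trimethylsilyl ether F1. The Swern conditions of step 13 then give the aldehyde F2, which can no longer close to a lactol. TBSOTf/Et3N converts the butenolide into the 2-silyloxyfuran F3, and BF3·OEt2 at 2 mM closes the ten-membered ring by an ordinary intramolecular vinylogous Mukaiyama aldol addition to the carbinol F4 (both C5/C6 epimers serve). Mesylation gives the mesylate F5, DBU eliminates it to the protected ylidene lactone F6, and HF·pyridine removes the three silyl groups to give 25.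

Step 10 (catalyst-controlled aldol on a sensitive, conjugated aldehyde; C8 selectivity). If the C8 ratio is poor, the mixture is taken through steps 11 and 12, and the fallback sets out from 19 (as its C8 epimer mixture) and comes back at 19 as one isomer. PPTS in MeOH removes both TES groups to give the triol F7. MnO2 oxidises only the allylic C8 carbinol to the β-hydroxy ketone F8. Et2BOMe/NaBH4 at −78 °C (Narasaka–Prasad 1,3-syn reduction directed by the C10 hydroxyl) gives the single 8S triol F9. TESCl/imidazole then silylates the primary and secondary hydroxyls again to give 19.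

Step 13 (direct oxidation of a neopentyl-type primary TES ether beside a second TES ether). If the oxidation stalls or strips the C8 silyl group, the fallback sets out from 19 and comes back at 21. Brief PPTS/MeOH at −10 °C cleaves only the primary TES ether to the primary alcohol F10, and Parikh–Doering oxidation (SO3·pyridine, DMSO, i-Pr2NEt) of F10 gives the aldehyde that closes to 21.

Further compounds
F1 | step 14 | C10 trimethylsilyl ether of 19 | CC[Si](CC)(CC)OC[C@@]1(C)CC[C@H](O1)[C@](C)(O[Si](C)(C)C)C[C@H](O[Si](CC)(CC)CC)C2=C(CO[Si](C)(C)C(C)(C)C)C(=O)OC2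
F2 | step 14 | C5 aldehyde with C10 trimethylsilyl ether (open form, no lactol) | O=C[C@@]1(C)CC[C@H](O1)[C@](C)(O[Si](C)(C)C)C[C@H](O[Si](CC)(CC)CC)C2=C(CO[Si](C)(C)C(C)(C)C)C(=O)OC2
F3 | step 14 | 2-(tert-butyldimethylsilyloxy)furan of F2 | O=C[C@@]1(C)CC[C@H](O1)[C@](C)(O[Si](C)(C)C)C[C@H](O[Si](CC)(CC)CC)c2coc(O[Si](C)(C)C(C)(C)C)c2CO[Si](C)(C)C(C)(C)C
F4 | step 14 | ten-membered vinylogous aldol carbinol (C5–OH, C6–H; C5/C6 epimers) | CC(C)(C)[Si](C)(C)OCC1=C2C(C(O)[C@@]3(C)CC[C@H](O3)[C@](C)(O[Si](C)(C)C)C[C@@H]2O[Si](CC)(CC)CC)OC1=O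
F5 | step 14 | C5 mesylate of F4 | CC(C)(C)[Si](C)(C)OCC1=C2C(C(OS(C)(=O)=O)[C@@]3(C)CC[C@H](O3)[C@](C)(O[Si](C)(C)C)C[C@@H]2O[Si](CC)(CC)CC)OC1=O
F6 | step 14 | C10 trimethylsilyl ether of 24 (protected ylidene lactone) | CC(C)(C)[Si](C)(C)OCC1=C2/C(=C\[C@@]3(C)CC[C@H](O3)[C@](C)(O[Si](C)(C)C)C[C@@H]2O[Si](CC)(CC)CC)OC1=O
F7 | step 10 | C5,C8,C10-triol from 19 (C8 epimer mixture, C13 silyl ether kept) | OC[C@@]1(C)CC[C@H](O1)[C@](C)(O)CC(O)C2=C(CO[Si](C)(C)C(C)(C)C)C(=O)OC2
F8 | step 10 | C8 ketone of F7 (β-hydroxy ketone) | OC[C@@]1(C)CC[C@H](O1)[C@](C)(O)CC(=O)C2=C(CO[Si](C)(C)C(C)(C)C)C(=O)OC2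
F9 | step 10 | (8S,10R)-triol (1,3-syn) | OC[C@@]1(C)CC[C@H](O1)[C@](C)(O)C[C@H](O)C2=C(CO[Si](C)(C)C(C)(C)C)C(=O)OC2
F10 | step 13 | primary C5 alcohol from 19 (C8 triethylsilyl ether kept) | OC[C@@]1(C)CC[C@H](O1)[C@](C)(O)C[C@H](O[Si](CC)(CC)CC)C2=C(CO[Si](C)(C)C(C)(C)C)C(=O)OC2
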